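**Strategy.** Everything rests on cutting pyran ring C at C4–C4a and O1–C2, which leaves a ring-A phenol and a three-carbon 2-arylacrolein (C2–C3–C4) bearing ring B on C3. The key step exploits two features: C4a is the only unsubstituted carbon ortho to the oxygen on C8a of ring A (and para to the 7-OMe), and C3, the sole stereocentre, is the α-carbon of that enal. In one chiral-amine-catalysed operation C4 is joined to C4a, C3 is protonated face-selectively and O1 closes on C2 as a lactol. The precursors are 4-(benzyloxy)-2,3-dimethoxyphenol and 2-[2,5-bis(benzyloxy)-3,4-dimethoxyphenyl]prop-2-enal, both derived from 2,3-dimethoxy-1,4-benzoquinone, with benzyl ethers masking the quinone and the 6-OH.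

Key step: step 7

Remark: 2,3-dimethoxy-1,4-benzoquinone is taken as a catalogue compound. The target is (3S); the catalyst antipode that delivers 3S (both are available from L- or D-tert-leucine) is assumed to be fixed by a trial run.

**Step 1**
Reactants: 1 2,3-dimethoxy-1,4-benzoquinone
Product: 2 2,3-dimethoxybenzene-1,4-diol
Conditions: Na2S2O4 (aq), EtOAc, rt, Ar
Reagents that add atoms: none
Why: Quinone reduction with dithionite is the standard two-electron reduction of benzoquinones, leaves the methyl ethers untouched and should give the hydroquinone, which is kept under argon to prevent re-oxidation.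

**Step 2**
Reactants: 2 2,3-dimethoxybenzene-1,4-diol; 3 benzyl bromide
Product: 4 4-(benzyloxy)-2,3-dimethoxyphenol
Conditions: 2 (2.5 equiv), BnBr (1.0 equiv), K2CO3 (1.1 equiv), DMF, 0 °C → rt, Ar
Reagents that add atoms: none
Why: Williamson ether synthesis on a symmetrical hydroquinone used in excess should favour the single possible mono-ether, with unreacted 2 recovered by base extraction and any bis-ether being compound 5 of the other branch.

**Step 3**
Reactants: 2 2,3-dimethoxybenzene-1,4-diol; 3 benzyl bromide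
Product: 5 1,4-bis(benzyloxy)-2,3-dimethoxybenzene
Conditions: BnBr (2.5 equiv), K2CO3 (3 equiv), DMF, 60 °C, Ar
Reagents that add atoms: benzyl bromide (second equivalent), BrCc1ccccc1
Why: Exhaustive Williamson benzylation, in which each of the two phenolic hydroxyls takes up one equivalent of benzyl bromide, is routine and should give the symmetrical bis-ether.

**Step 4**
Reactants: 5 1,4-bis(benzyloxy)-2,3-dimethoxybenzene
Product: 6 2,5-bis(benzyloxy)-3,4-dimethoxybenzaldehyde
Conditions: POCl3 (2 equiv), DMF, 0 → 70 °C; then ice–water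
Reagents that add atoms: N,N-dimethylformamide, CN(C)C=O (formyl carbon); water, O (aldehyde oxygen)
Why: Vilsmeier–Haack formylation of a tetra-alkoxybenzene whose two free positions are equivalent by symmetry can give only one aldehyde, and benzyl aryl ethers tolerate the chloroiminium reagent.

**Step 5**
Reactants: 6 2,5-bis(benzyloxy)-3,4-dimethoxybenzaldehyde
Product: 8 2-[2,5-bis(benzyloxy)-3,4-dimethoxyphenyl]acetaldehyde, via enol ether 7 (not isolated)
Conditions: Ph3P(CH2OMe)Cl (1.5 equiv), KOt-Bu (1.4 equiv), THF, 0 °C → rt; then 2 M aq. HCl, THF, 40 °C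
Reagents that add atoms: (methoxymethyl)triphenylphosphonium chloride, COC[P+](c1ccccc1)(c1ccccc1)c1ccccc1.[Cl-]; water, O
Why: Wittig one-carbon homologation with the methoxymethylene ylide followed by mild acid hydrolysis of the enol ether is the standard way from ArCHO to ArCH2CHO and leaves benzyl ethers intact.

**Step 6**
Reactants: 8 2-[2,5-bis(benzyloxy)-3,4-dimethoxyphenyl]acetaldehyde; 9 formaldehyde
Product: 10 2-[2,5-bis(benzyloxy)-3,4-dimethoxyphenyl]prop-2-enal
Conditions: 37% aq. HCHO (1.2 equiv), pyrrolidine (10 mol%), propionic acid (10 mol%), i-PrOH, 45 °C; used at once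
Reagents that add atoms: none
Why: Amine-catalysed Mannich condensation with β-elimination (α-methylenation of an aldehyde) should convert the arylacetaldehyde, through its enamine and the formaldehyde iminium ion, into the conjugated 2-arylacrolein, which is used immediately to avoid dimerisation.

**Step 7**
Reactants: 4 4-(benzyloxy)-2,3-dimethoxyphenol; 10 2-[2,5-bis(benzyloxy)-3,4-dimethoxyphenyl]prop-2-enal
Product: 12 (3S)-6-(benzyloxy)-3-[2,5-bis(benzyloxy)-3,4-dimethoxyphenyl]-7,8-dimethoxychroman-2-ol (C2 epimer mixture), via hydroxy aldehyde 11 (not isolated)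
Conditions: 4 (1.0 equiv), 10 (1.3 equiv), N1,N1-diethyl-3,3-dimethylbutane-1,2-diamine·TfOH (20 mol%; the antipode that delivers 3S), CHCl3 (undried), 0 °C → rt, Ar
Reagents that add atoms: none
Why: Proposed new method: the primary amine condenses with enal 10 to an α-aryl iminium ion, C6 of phenol 4 (the future C4a) adds to its unsubstituted CH2 terminus to make C4–C4a while the phenolic OH is hydrogen-bonded to the catalyst salt, and the aryl-conjugated enamine left after rearomatisation is protonated at the future C3 by the adjacent tertiary ammonium group before hydrolysis releases hydroxy aldehyde 11. The closest known reaction types are primary-amine-catalysed Friedel–Crafts additions of indoles to α-substituted acroleins with enantioselective enamine protonation and secondary-amine-catalysed phenol or naphthol annulations of enals to chroman-2-ols; their combination on a 2-arylacrolein is untested. Ring C closes by 6-exo-trig attack of the phenolic oxygen on the aldehyde carbon (O1–C2), which gives lactol 12 and takes the epimerisable α-aryl aldehyde out of the enol/enamine manifold. C3 is controlled by the catalyst, which shields one face of the enamine and delivers the proton intramolecularly to the other, whereas the anomeric C2 forms as a mixture that step 8 erases. The step needs C- over O-alkylation and attack ortho to the hydroxyl: oxa-Michael addition is reversible while C-addition becomes irreversible on rearomatisation, and C6 is the only open ortho position of 4, activated by the OH and the para-OMe, whereas the other free carbon (C5) sits next to the benzyl ether and is not reached by the hydrogen-bonded delivery.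

**Step 8**
Reactants: 12 (3S)-6-(benzyloxy)-3-[2,5-bis(benzyloxy)-3,4-dimethoxyphenyl]-7,8-dimethoxychroman-2-ol
Product: 13 (3S)-6-(benzyloxy)-3-[2,5-bis(benzyloxy)-3,4-dimethoxyphenyl]-7,8-dimethoxychroman
Conditions: Et3SiH (3 equiv), BF3·OEt2 (1.5 equiv), CH2Cl2, −78 → −40 °C; aqueous work-up
Reagents that add atoms: none
Why: Ionic hydrogenation of a lactol, in which BF3 ionises the anomeric hydroxyl to an aryl oxocarbenium ion that triethylsilane reduces at C2 at low temperature, should keep O1–C2 in place and leave the S configuration at C3 untouched as long as the ion is trapped before it can tautomerise.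

**Step 9**
Reactants: 13 (3S)-6-(benzyloxy)-3-[2,5-bis(benzyloxy)-3,4-dimethoxyphenyl]-7,8-dimethoxychroman
Product: 15 5-[(3S)-6-hydroxy-7,8-dimethoxychroman-3-yl]-2,3-dimethoxycyclohexa-2,5-diene-1,4-dione (CNP0302517.1), via hydroquinone 14 (not isolated)
Conditions: H2 (1 atm), 10% Pd/C, EtOAc, rt; filter under Ar; then Ag2O (1.2 equiv), MgSO4, rt
Reagents that add atoms: none
Why: Hydrogenolysis of the three benzyl aryl ethers over Pd/C should give the ring-B hydroquinone, which silver(I) oxide oxidises to the quinone far more readily than the ring-A mono-phenol (a hydroquinone mono-ether), while C3 takes no part.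

**Compound list**
1 | 2,3-dimethoxy-1,4-benzoquinone | COC1=C(OC)C(=O)C=CC1=O | starting material
2 | 2,3-dimethoxybenzene-1,4-diol | COc1c(O)ccc(O)c1OC | intermediate
3 | benzyl bromide | BrCc1ccccc1 | starting material
4 | 4-(benzyloxy)-2,3-dimethoxyphenol | COc1c(O)ccc(OCc2ccccc2)c1OC | intermediate
5 | 1,4-bis(benzyloxy)-2,3-dimethoxybenzene | COc1c(OCc2ccccc2)ccc(OCc2ccccc2)c1OC | intermediate
6 | 2,5-bis(benzyloxy)-3,4-dimethoxybenzaldehyde | O=Cc1cc(OCc2ccccc2)c(OC)c(OC)c1OCc1ccccc1 | intermediate
7 | 1,4-bis(benzyloxy)-2,3-dimethoxy-5-(2-methoxyethenyl)benzene (E/Z mixture) | COC=Cc1cc(OCc2ccccc2)c(OC)c(OC)c1OCc1ccccc1 | intermediate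
8 | 2-[2,5-bis(benzyloxy)-3,4-dimethoxyphenyl]acetaldehyde | O=CCc1cc(OCc2ccccc2)c(OC)c(OC)c1OCc1ccccc1 | intermediate
9 | formaldehyde | C=O | starting material
10 | 2-[2,5-bis(benzyloxy)-3,4-dimethoxyphenyl]prop-2-enal | C=C(C=O)c1cc(OCc2ccccc2)c(OC)c(OC)c1OCc1ccccc1 | intermediate
11 | (2S)-2-[2,5-bis(benzyloxy)-3,4-dimethoxyphenyl]-3-[5-(benzyloxy)-2-hydroxy-3,4-dimethoxyphenyl]propanal | O=C[C@@H](Cc1cc(OCc2ccccc2)c(OC)c(OC)c1O)c1cc(OCc2ccccc2)c(OC)c(OC)c1OCc1ccccc1 | intermediate
12 | (3S)-6-(benzyloxy)-3-[2,5-bis(benzyloxy)-3,4-dimethoxyphenyl]-7,8-dimethoxychroman-2-ol (C2 epimer mixture) | COc1c(OC)c(OCc2ccccc2)cc([C@H]2C(O)Oc3c(cc(OCc4ccccc4)c(OC)c3OC)C2)c1OCc1ccccc1 | intermediate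
13 | (3S)-6-(benzyloxy)-3-[2,5-bis(benzyloxy)-3,4-dimethoxyphenyl]-7,8-dimethoxychroman | COc1c(OC)c(OCc2ccccc2)cc([C@H]2COc3c(cc(OCc4ccccc4)c(OC)c3OC)C2)c1OCc1ccccc1 | intermediate
14 | 2-[(3S)-6-hydroxy-7,8-dimethoxychroman-3-yl]-5,6-dimethoxybenzene-1,4-diol | COc1c(OC)c(O)cc([C@H]2COc3c(cc(O)c(OC)c3OC)C2)c1O | intermediate
15 | 5-[(3S)-6-hydroxy-7,8-dimethoxychroman-3-yl]-2,3-dimethoxycyclohexa-2,5-diene-1,4-dione | COC1=C(OC)C(=O)C([C@H]2COc3c(cc(O)c(OC)c3OC)C2)=CC1=O | target

**Step count.** Total: 9 steps. Longest linear sequence: 8 steps (1, 3, 4, 5, 6, 7, 8, 9); the phenol branch (1, 2) joins at step 7.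

**Steps most likely to fail**

Step 7 (Proposed new method). The phenol may add too slowly to the hindered α-aryl iminium ion, the enamine may be protonated with poor facial selectivity, or the lactol may epimerise through its open form under the amine salt. The fallback uses known chemistry and sets the stereocentre by asymmetric hydrogenation instead of protonation. It sets out from phenol 4 and aldehyde 8 and returns at chroman 13, so steps 6–8 are bypassed. Magnesium-mediated ortho-formylation of 4 (MgCl2, Et3N, paraformaldehyde, MeCN, reflux) should give 5-(benzyloxy)-2-hydroxy-3,4-dimethoxybenzaldehyde F1, and Pinnick oxidation of 8 (NaClO2, NaH2PO4, 2-methyl-2-butene, t-BuOH/H2O) should give 2-[2,5-bis(benzyloxy)-3,4-dimethoxyphenyl]acetic acid F2. Perkin condensation of F1 with F2 (Ac2O, Et3N, 110 °C) should give 6-(benzyloxy)-3-[2,5-bis(benzyloxy)-3,4-dimethoxyphenyl]-7,8-dimethoxy-2H-chromen-2-one F3. DIBAL-H (CH2Cl2, −78 → 0 °C) should reduce the lactone to 4-(benzyloxy)-6-{(1Z)-2-[2,5-bis(benzyloxy)-3,4-dimethoxyphenyl]-3-hydroxyprop-1-en-1-yl}-2,3-dimethoxyphenol F4. Mitsunobu etherification (PPh3, DIAD, THF) should close this to 6-(benzyloxy)-3-[2,5-bis(benzyloxy)-3,4-dimethoxyphenyl]-7,8-dimethoxy-2H-chromene F5. Iridium-catalysed asymmetric hydrogenation of the C3=C4 bond (chiral Ir–phosphine-oxazoline catalyst, H2, CH2Cl2), with the ligand antipode chosen for 3S, should then deliver 13.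

Step 8. The oxocarbenium ion may lose the C3 proton to give the 4H-chromene enol ether, whose reduction would erode the C3 configuration, or the open hydroxy aldehyde may be reduced instead of the cyclic ion. The fallback runs from lactol 12 to chroman 13 without a cation at C2. NaBH4 (MeOH/THF, 0 °C) should reduce 12 through its open form to (2S)-2-[2,5-bis(benzyloxy)-3,4-dimethoxyphenyl]-3-[5-(benzyloxy)-2-hydroxy-3,4-dimethoxyphenyl]propan-1-ol F6. Mitsunobu cyclisation (PPh3, DIAD, THF, 0 °C → rt) of the only free phenol onto the primary alcohol should then give 13 by SN2 displacement away from the stereocentre.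

Step 6. The enolisable arylacetaldehyde may undergo self-aldol condensation or over-hydroxymethylation, and the 2-arylacrolein may dimerise or polymerise under amine catalysis and heat. The fallback runs from arene 5 to enal 10 (steps 4–6 bypassed) and ends with an amine-free oxidation, so the enal can be made just before use. NBS (MeCN, 0 °C → rt) should give 1,4-bis(benzyloxy)-5-bromo-2,3-dimethoxybenzene F7. Conversion to the Grignard reagent (Mg, THF) and copper-catalysed carbomagnesiation of propargyl alcohol (pre-deprotonated with i-PrMgCl; CuI 10 mol%, THF/Et2O, reflux) should give 2-[2,5-bis(benzyloxy)-3,4-dimethoxyphenyl]prop-2-en-1-ol F8. MnO2 (CH2Cl2, rt) should oxidise the allylic alcohol to 10.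

**Further compounds**
F1 | step 7 | 5-(benzyloxy)-2-hydroxy-3,4-dimethoxybenzaldehyde | O=Cc1cc(OCc2ccccc2)c(OC)c(OC)c1O
F2 | step 7 | 2-[2,5-bis(benzyloxy)-3,4-dimethoxyphenyl]acetic acid | OC(=O)Cc1cc(OCc2ccccc2)c(OC)c(OC)c1OCc1ccccc1
F3 | step 7 | 6-(benzyloxy)-3-[2,5-bis(benzyloxy)-3,4-dimethoxyphenyl]-7,8-dimethoxy-2H-chromen-2-one | O=C1Oc2c(OC)c(OC)c(OCc3ccccc3)cc2C=C1c1cc(OCc2ccccc2)c(OC)c(OC)c1OCc1ccccc1
F4 | step 7 | 4-(benzyloxy)-6-{(1Z)-2-[2,5-bis(benzyloxy)-3,4-dimethoxyphenyl]-3-hydroxyprop-1-en-1-yl}-2,3-dimethoxyphenol | OC/C(=C\c1cc(OCc2ccccc2)c(OC)c(OC)c1O)c1cc(OCc2ccccc2)c(OC)c(OC)c1OCc1ccccc1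
F5 | step 7 | 6-(benzyloxy)-3-[2,5-bis(benzyloxy)-3,4-dimethoxyphenyl]-7,8-dimethoxy-2H-chromene | COc1c(OC)c(OCc2ccccc2)cc2C=C(c3cc(OCc4ccccc4)c(OC)c(OC)c3OCc3ccccc3)COc12
F6 | step 8 | (2S)-2-[2,5-bis(benzyloxy)-3,4-dimethoxyphenyl]-3-[5-(benzyloxy)-2-hydroxy-3,4-dimethoxyphenyl]propan-1-ol | OC[C@@H](Cc1cc(OCc2ccccc2)c(OC)c(OC)c1O)c1cc(OCc2ccccc2)c(OC)c(OC)c1OCc1ccccc1
F7 | step 6 | 1,4-bis(benzyloxy)-5-bromo-2,3-dimethoxybenzene | Brc1cc(OCc2ccccc2)c(OC)c(OC)c1OCc1ccccc1
F8 | step 6 | 2-[2,5-bis(benzyloxy)-3,4-dimethoxyphenyl]prop-2-en-1-ol | C=C(CO)c1cc(OCc2ccccc2)c(OC)c(OC)c1OCc1ccccc1
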